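(The numbers in the tables come from a simulation for substances that don't exist; noise was put on by code.)

In molar, not in percent, the red run has something to say.

| flask | substrate | partner | remark | time |
|---|---|---|---|---|
| ochre | 0.70 M | 1 M | run made earlier |  |
| red | 2.3 M | 1 M | run made earlier |  |
| Friday's | 0.50 M | 1.00 M |  | 30 h |
| Sunday's | 0.80 M | 1.00 M |  | 30 h |
| Tuesday's | 1.2 M | 1.00 M |  | 30 h |
| Thursday's | 1.5 M | 1.00 M |  | 30 h |

| run | time / h | target / % | substrate / % |
|---|---|---|---|
| ochre | 1.33 | 14 | 55 |
| ochre | 2.50 | 16 | 43 |
| ochre | 4.00 | 6 | 33 |
| ochre | 8.00 | 3 | 19 |
| ochre | 15.0 | 1 | 13 |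
| red | 3.00 | 3 | 63 |
| red | 6.00 | 0 | 60 |
| red | 10.0 | 3 | 63 |
| red | 12.0 | 1 | 57 |
| red | 15.0 | 2 | 58 |

(scatter of a reading: 1.5 percentage points)

- a reading or a percentage of target counts all its forms, free or not
- the concentration of target that is asked is that of its free form alone
- "hardly changes" means that all values lie within two and a half points (for a concentration: within two and a half percent of the largest)
- a reading of substrate is of its free form alone
- a step back or a flat step of under half a percent of the largest counts as no turn

- [target] (only what is free in solution) at the end for Friday's, Sunday's, Tuesday's, Thursday's, in this order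
- how the row runs (hardly changes / falls, then rises / rises all the way / falls all the way / rises, then falls)

What do the earlier runs show at first sight? The ochre substrate keeps falling, to 13 % at 15.0 h. The red substrate stays between 57 % and 63 %.

Why should the red substrate stall while plenty of it stands there? I suspect the partner, charged at 1 M against 2.3 M of substrate, as the limiting reagent of the red run.

How much does that partner charge take? The five red readings average 60.2 %, so the substrate consumed comes to 0.915 M. Call this the capacity, the substrate consumed by that partner charge before the substrate stalls. It is a reading, with the scatter of the readings in it.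

One flask only? The ochre run is the test: its 0.70 M lies below the capacity, and its substrate was still falling over the last two readings, from 19 % at 8.00 h to 13 % at 15.0 h.

And target? In the ochre run it read 16 % at 2.50 h and 1 % at 15.0 h, so it passes through. As I read the runs, it forms from substrate and partner together. A charge well under the capacity should end short of substrate, and one well over it short of partner. So I commit to a row that rises, then falls, turning near the capacity, with Sunday's 0.80 M under it and Tuesday's 1.2 M over it.

The weak spot? The capacity gives no height for the row. It does give the substrate left over a charge above it: 0.285 M on Tuesday's and 0.585 M on Thursday's.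

The forecast gives 3.000 × 10⁻⁴ M, 0.0023 M, 0.0026 M, 0.002 M, so rises, then falls, and it holds that “Target behaves as a short-lived intermediate”.

The flask gives 0.00342 M, 0.00545 M, 0.00632 M, 0.00609 M, so rises, then falls, and Friday's value is 11.4 times the forecast's.

    substrate + partner ⇌ target (K = 0.850 M⁻¹, k = 1.20 × 10⁻⁴ M⁻¹ s⁻¹)
    substrate + partner ⇌ isomer of the product (K = 2.50 M⁻¹, k = 6.20 × 10⁻⁵ M⁻¹ s⁻¹)
    target → over-reaction product (k = 2.80 × 10⁻⁴ s⁻¹)
    partner → decomposed reagent (k = 3.30 × 10⁻⁶ s⁻¹)
    partner + target ⇌ idle adduct, settled at all times (K = 0.480 M⁻¹)

The row turns at 1.2 M, above the capacity of 0.915 M read from the red run. On Tuesday's, the capacity left 0.285 M of substrate to expect, and 0.326 M stands at 30.0 h, with 6.6 % of the partner charge remaining. On Thursday's, it left 0.585 M to expect, and 0.578 M stands at 30.0 h, with 3.6 % of the partner charge remaining.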